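## Structural features

The target contains three rings. Ring A is a tropone whose carbonyl is flanked by C–CO2Me and C–CH3, followed by a second C–CH3 and the only ring C–H. Ring B is a 2,3-dihydrofuran fused to the two remaining tropone carbons. Ring C is a cyclohexane that shares the oxygen-bearing sp3 carbon of ring B as a spiro centre.

The four stereocentres are contiguous on ring C (carvone numbering): C5 (S, CH carrying the 2-hydroxypropan-2-yl group), C6 (R, quaternary, methyl and 2-carboxyethyl), spiro C1 (S) and C2 (S, CH–CH3). In the preferred chair the C2 methyl, the C5 substituent and the C6 chain are equatorial, the C6 methyl is axial, and the spiro C–O bond is axial, cis to the chain and to the C2 methyl.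

Fragile points are:
- the tertiary alcohol (ionisation, dehydration);
- the tropone (nucleophiles, reductants);
- the spiro ether oxygen, which becomes a leaving group whenever a precursor places it β to an enolisable carbonyl;
- the two carboxyl carbons, which must end in different states (methyl ester on ring A, free acid on the chain).

The real difficulty is twofold: a fully substituted spiro ether carbon wedged between a quaternary carbon and a methine, and placing the ether oxygen on the tropone carbon next to C(CH3)–C=O rather than on the one next to the ring C–H.

The key step exploits the match between the five tropone carbons C(CH3)–C(=O)–C(CO2Me)=C(CH3)–CH and a 2,5-dimethyl-4-(methoxycarbonyl)-3-oxidopyrylium. The two ring-fusion carbons are the C=C of a spiro 2,3-dihydrofuran that already holds the spiro centre and all of ring C.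

## Logic of the disconnections

**28 ⇒ 26 ⇒ 25.** The carboxyl C–O bonds are traced back to a CH2–OH, and both hydroxyls to O–Si bonds. An ester on the chain would be attacked by the ylide and acetylide reagents needed earlier, and would later have to be hydrolysed next to the ring-A ester. Gain: the chain terminus is inert from step 6 to step 17 and the two carboxyls are differentiated by construction. Demand: step 18 must oxidise a primary alcohol without touching tropone or tertiary alcohol, and step 17 must free a tertiary silyl ether without ionising it.

**25 ⇒ 23 ⇒ 22.** Water is added back across ring A so that one oxygen bridges the ring CH carbon and the methyl-bearing carbon next to the carbonyl. This is done because 22 is the direct product of a cycloaddition that delivers all seven ring carbons with their substituents. Gain: the aromatic ring differs from a bicyclic adduct only by one molecule of water, and the bridge stereocentres are transient. Demand: the forward opening must break the allylic C–O bond first (step 15), and the oxidation and dehydration (step 16) must never leave the spiro ether oxygen β to an enolisable C–H.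

**22 ⇒ 12 + 20 (through 21).** Both C–C bonds from the ring-fusion carbons are cut: O-bearing fusion carbon to C(CH3), and CH2-bearing fusion carbon to the ring CH. Gain: full convergence (a nine-step and a four-step fragment) and no new permanent stereocentre. Demand: the regiochemical pairing of the two termini, an enol ether that survives amine base, and a ylide that is trapped before it dimerises.

**20 ⇒ 19 ⇒ 18 ⇒ 16 ⇒ 13 + 14.** The acetal O–acyl bond is cut, then the pyranone is traced to a furan carrying a furylic hydroxyl, then the furylic C–O bond, then the furan C–C and C–O bonds. Gain: two commodity chemicals. Demand: a furan from 13 and 14 carries an ethyl group, so the furylic oxygen must be introduced selectively (step 11) before the oxidative ring expansion can work.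

**12 ⇒ 11 ⇒ 10 ⇒ 9.** The enol ether O–CH bond, the propargylic C–C bond and the epoxide C–C and C–O bonds are cut back to a ketone. Gain: the spiro centre comes from a carbonyl carbon. Demand: the methylene must be delivered equatorially so that the oxygen ends axial, and the alkyne must be introduced with no electrophilic ester in the molecule.

**9 ⇒ 7 ⇒ 6 ⇒ 4 ⇒ 3.** Two O–Si bonds, the tertiary C–O bond (from a 1,1-disubstituted alkene), the primary C–O bond (from a terminal alkene) and one C–H bond (from an enone) are removed. Gain: all oxygen functions of ring C are traced to alkenes. Demand: chemoselection among three alkenes, and setting C2 by equilibration only once the C5 group is large enough to lock the chair.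

**3 ⇒ 2 ⇒ 1.** Both C–C bonds at the quaternary carbon are cut. Gain: the remaining stereocentre comes from the chiral pool. Demand: methyl must go in first and allyl second, because the second electrophile enters trans to the C5 substituent.

## Other disconnections considered

**Alternative 1:** The cut is the ring-C bond between the quaternary carbon and the CH carrying the three-carbon unit, so ring C would be closed from a chain instead of being taken from 1.

- Forward step: dihydropyran enol ether A1 (with the CH–CH3 stereocentre and a tethered allylsilane) is oxidised at a carbon anode in methanol. The radical cation is attacked at its methyl-bearing β-carbon by the allylsilane, loss of silicon gives the isopropenyl group, and methanol traps the oxocarbenium ion to give bicyclic ketal A2.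
- In its favour: the most congested C–C bond of ring C is made by umpolung in one reagent-free step. A2 holds the future spiro carbon at the ketone level and the future carboxyl carbon at the aldehyde level, so steps 4 and 18 would have no counterpart. On oxidation-level economy this alternative is the better plan.
- Against it: two new stereocentres, one quaternary, must be set relative to a single CH–CH3 centre in a radical-cation cyclisation onto a tetrasubstituted enol ether, with only a chair-like transition state as control. A1 needs its own enantioselective synthesis, and A2 does nothing for ring A or the spiro ether.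
- Comparison: structurally it solves ring C only. Mechanistically it trades a predictable enolate alkylation for a less predictable oxidative cyclisation. In step count it should be longer. In functional-group tolerance of the key step it is the equal of the chosen plan.

**Alternative 2:** The cut removes two ring-C bonds (quaternary carbon to the oxygen-bearing carbon, ester-bearing CH to the ring CH2), giving silyloxy diene A3 and enal A4.

- Forward step: a cationic oxazaborolidine (the HNTf2-protonated B-(2-methylphenyl) oxazaborolidine from diphenylprolinol, one enantiomer) catalyses the Diels–Alder reaction to cyclohexene A5, with a formyl-bearing quaternary carbon and a trans ester.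
- In its favour: the absolute configuration comes from the catalyst, so either enantiomer is accessible; in flexibility this is better than a chiral-pool start. The aldehyde is a direct handle for the two-carbon extension and the ester gives the tertiary alcohol by double methyl addition, which is the equal of, or better than, the selective hydroboration and hydration of steps 4 and 5.
- Against it: the dienophile is a trisubstituted, doubly activated alkene whose regiochemistry depends on the aldehyde outweighing the ester, and A3 is labile. After the cycloaddition a homologation, a Grignard addition, a face-selective alkene reduction to set CH–CH3 and conversion of the silyloxy carbon into the ketone are still needed.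
- Comparison: structurally it reaches the same ketone as 9 and again stops short of ring A. Mechanistically a catalyst-controlled [4+2] replaces substrate-controlled alkylation. In step economy it is poorer than the six steps from 1 to 9.

**Alternative 3:** The cut removes both bonds of the ester-bearing tropone carbon.

- Forward step: ring A arises by one-carbon enlargement of cis-fused tetrahydrofuran–cyclohexanone A6 with methyl diazoacetate A7 under oxonium-salt activation; a 1,2-shift with loss of N2 gives cycloheptanone β-keto ester A8.
- In its favour: the ether oxygen is already placed in A6, so the regiochemical question that burdens the chosen key step does not arise. On this point the alternative is better. The ester carbon is inserted exactly between the carbonyl and a methyl-bearing carbon.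
- Against it: two similar methyl-bearing α-carbons compete in the migration, with only the inductive effect of the ring oxygen to tell them apart, and a second insertion can follow. A8 is six hydrogens away from the tropone, so three dehydrogenations must pass through intermediates in which the ring ether is β to an enolisable carbonyl. Several sp3 centres of A6 are built only to be erased, and A6 needs a longer synthesis than 12.
- Comparison: structurally the chosen plan brings all seven ring carbons at an oxidation level one water away from the tropone. Mechanistically a cationic rearrangement replaces a cycloaddition. In step economy the alternative is clearly longer.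

Key step: step 14

Remarks on the chemistry (one line each):
- A furan made from 13 and 14 bears a 2-ethyl group and cannot undergo oxidative ring expansion until the furylic carbon carries a hydroxyl; step 11 supplies it.
- Assumption: a side-chain methyl ester and a free tertiary alcohol are unsuitable spectators (attack by ylide and acetylide, no differentiation from the ring-A ester), so 12 and 22 carry a silylated primary alcohol and a silylated tertiary alcohol; their skeletons are unchanged.
- Samarium diiodide is expected to break the allylic bridge C–O bond of 22, not the ketone-side one; the end game is written for that outcome, which also keeps the spiro ether safe during aromatisation.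

## Steps

Step 1
Reactants: 1 (S)-(+)-carvone
Product: 2 (5S)-2,6-dimethyl-5-(prop-1-en-2-yl)cyclohex-2-en-1-one (6-methylcarvone; both C6 epimers)
Conditions: LiN(i-Pr)2, THF, −78 °C; MeI, −78 to 0 °C
Reagents that add atoms: iodomethane, CI
Why: Kinetic deprotonation at the α′-methylene gives the cross-conjugated lithium dienolate, which is C-methylated (enolate alkylation); the C6 configuration is irrelevant because this centre is enolised again in step 2.

Step 2
Reactants: 2 (5S)-2,6-dimethyl-5-(prop-1-en-2-yl)cyclohex-2-en-1-one
Product: 3 (5R,6R)-2,6-dimethyl-6-(prop-2-en-1-yl)-5-(prop-1-en-2-yl)cyclohex-2-en-1-one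
Conditions: LiN(i-Pr)2, THF, −78 °C; allyl bromide, DMPU, −78 to 0 °C
Reagents that add atoms: allyl bromide, C=CCBr
Why: The α′-methine is deprotonated kinetically and the enolate is allylated on the face opposite the neighbouring isopropenyl group (substrate-controlled enolate alkylation), which sets the quaternary centre with the three-carbon chain trans and the methyl cis to that group; the order methyl first, allyl second is what gives this relative configuration.

Step 3
Reactants: 3 (5R,6R)-2,6-dimethyl-6-(prop-2-en-1-yl)-5-(prop-1-en-2-yl)cyclohex-2-en-1-one
Product: 4 (5R,6R)-2,6-dimethyl-6-(prop-2-en-1-yl)-5-(prop-1-en-2-yl)cyclohexan-1-one (both C2 epimers)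
Conditions: Li[HB(s-Bu)3], THF, −78 °C; aq. NH4Cl
Reagents that add atoms: none
Why: The bulky hydride adds 1,4 to the enone, whose carbonyl is screened by the quaternary carbon while the β-CH is open (conjugate reduction), and the isolated alkenes are untouched; C2 forms as an epimer mixture that is corrected under thermodynamic control in step 6.

Step 4
Reactants: 4 (5R,6R)-2,6-dimethyl-6-(prop-2-en-1-yl)-5-(prop-1-en-2-yl)cyclohexan-1-one
Product: 6 (5R,6R)-6-(3-hydroxypropyl)-2,6-dimethyl-5-(prop-1-en-2-yl)cyclohexan-1-one (both C2 epimers), via alkyl(disiamyl)borane 5 (not isolated)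
Conditions: (Sia)2BH (from BH3·SMe2 and 2-methylbut-2-ene), THF, 0 °C; then NaOH, H2O2, 0 °C to rt
Reagents that add atoms: hydrogen peroxide, OO
Why: Hydroboration–oxidation; the hindered dialkylborane discriminates strongly between the monosubstituted allyl alkene and the 1,1-disubstituted, more congested isopropenyl alkene and places boron on the terminal carbon, while the ketone next to a quaternary carbon should be reduced only slowly at 0 °C.

Step 5
Reactants: 6 (5R,6R)-6-(3-hydroxypropyl)-2,6-dimethyl-5-(prop-1-en-2-yl)cyclohexan-1-one
Product: 7 (5S,6R)-6-(3-hydroxypropyl)-5-(2-hydroxypropan-2-yl)-2,6-dimethylcyclohexan-1-one (both C2 epimers)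
Conditions: Co(acac)2 (cat.), PhSiH3, O2 (1 atm), THF, rt
Reagents that add atoms: dioxygen, O=O
Why: Mukaiyama hydration: hydrogen-atom transfer from a cobalt hydride to the 1,1-disubstituted alkene gives the tertiary radical, which is trapped by O2 and reduced to the Markovnikov alcohol; ketone and primary alcohol are inert and no stereocentre is formed.

Step 6
Reactants: 7 (5S,6R)-6-(3-hydroxypropyl)-5-(2-hydroxypropan-2-yl)-2,6-dimethylcyclohexan-1-one
Product: 9 (2S,5S,6R)-2,6-dimethyl-5-[2-(triethylsilyloxy)propan-2-yl]-6-[3-(triethylsilyloxy)propyl]cyclohexan-1-one, via bis(triethylsilyl) ether C2-epimer mixture 8 (not isolated)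
Conditions: TESOTf, 2,6-lutidine, CH2Cl2, −78 to 0 °C; then KOt-Bu (cat.), t-BuOH/THF, rt
Reagents that add atoms: triethylsilyl trifluoromethanesulfonate, CC[Si](CC)(CC)OS(=O)(=O)C(F)(F)F
Why: The silyl triflate with a hindered pyridine base silylates both the primary and the hindered tertiary hydroxyl; with the tert-alkyl group at C5 now locking the chair, catalytic alkoxide equilibrates the only enolisable centre (C2) to the equatorial-methyl epimer, because the other epimer would hold its methyl 1,3-diaxial to the axial methyl on the quaternary carbon.

Step 7
Reactants: 9 (2S,5S,6R)-2,6-dimethyl-5-[2-(triethylsilyloxy)propan-2-yl]-6-[3-(triethylsilyloxy)propyl]cyclohexan-1-one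
Product: 10 (3S,4R,5S,8S)-4,8-dimethyl-5-[2-(triethylsilyloxy)propan-2-yl]-4-[3-(triethylsilyloxy)propyl]-1-oxaspiro[2.5]octane
Conditions: Me3S(O)I, NaH, DMSO/THF, rt to 50 °C
Reagents that add atoms: trimethylsulfoxonium iodide, C[S+](C)(C)=O.[I-]
Why: Corey–Chaykovsky epoxidation with the stabilised sulfoxonium ylide, whose addition to the ketone is reversible, so ring closure should proceed from the betaine with the new CH2 equatorial and the oxygen axial (cis to the side chain and the C2 methyl), which is the spiro configuration required; the silyl ethers tolerate the conditions.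

Step 8
Reactants: 10 (3S,4R,5S,8S)-4,8-dimethyl-5-[2-(triethylsilyloxy)propan-2-yl]-4-[3-(triethylsilyloxy)propyl]-1-oxaspiro[2.5]octane
Product: 11 (1S,2R,3S,6S)-2,6-dimethyl-1-(prop-2-yn-1-yl)-3-[2-(triethylsilyloxy)propan-2-yl]-2-[3-(triethylsilyloxy)propyl]cyclohexan-1-ol
Conditions: LiC≡CH·H2NCH2CH2NH2, DMSO, rt to 45 °C; H2O
Reagents that add atoms: lithium acetylide–ethylenediamine complex, [Li+].[C-]#C.NCCN
Why: SN2 opening of the 2,2-disubstituted epoxide at its unsubstituted CH2 by acetylide in a dipolar aprotic solvent; the C–O bond at the spiro carbon is not touched, so its configuration is retained, and no ester is present to compete for the nucleophile.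

Step 9
Reactants: 11 (1S,2R,3S,6S)-2,6-dimethyl-1-(prop-2-yn-1-yl)-3-[2-(triethylsilyloxy)propan-2-yl]-2-[3-(triethylsilyloxy)propyl]cyclohexan-1-ol
Product: 12 (5S,6R,7S,10S)-6,10-dimethyl-7-[2-(triethylsilyloxy)propan-2-yl]-6-[3-(triethylsilyloxy)propyl]-1-oxaspiro[4.5]dec-2-ene
Conditions: Mo(CO)6 (cat.), Et3N, Et2O, hν (350 nm), rt
Reagents that add atoms: none
Why: Photogenerated Et3N·Mo(CO)5 isomerises the terminal alkyne to a molybdenum vinylidene, the tertiary hydroxyl adds to its carbene carbon (endo mode) and protodemetalation releases the 2,3-dihydrofuran (alkynol cycloisomerisation); the stereocentres are unaffected.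

Step 10
Reactants: 13 methyl 3-oxopentanoate; 14 chloroacetone
Product: 16 methyl 2-ethyl-4-methylfuran-3-carboxylate, via hydroxydihydrofuran 15 (not isolated)
Conditions: pyridine, 50 °C; then aq. HCl, rt
Reagents that add atoms: none
Why: Feist–Benary synthesis: aldol addition of the β-keto ester to the ketone carbonyl, O-alkylation of the enol by the chloromethyl group and acid-promoted dehydration give the 2,4-disubstituted furan-3-carboxylate rather than the 2,5-isomer of the C-alkylation pathway.

Step 11
Reactants: 16 methyl 2-ethyl-4-methylfuran-3-carboxylate
Product: 18 methyl 2-(1-hydroxyethyl)-4-methylfuran-3-carboxylate (racemic), via furylic bromide 17 (not isolated)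
Conditions: NBS, AIBN (cat.), PhCF3, 80 °C; then NaHCO3, acetone/H2O, 50 °C
Reagents that add atoms: water, O
Why: Wohl–Ziegler bromination should select the secondary furylic C–H of the ethyl group (the ester deactivates the ring toward electrophilic bromination), and the furyl-stabilised bromide is solvolysed in buffered aqueous acetone; the carbinol centre is racemic and disappears in step 14.

Step 12
Reactants: 18 methyl 2-(1-hydroxyethyl)-4-methylfuran-3-carboxylate
Product: 19 methyl 6-hydroxy-2,5-dimethyl-3-oxo-3,6-dihydro-2H-pyran-4-carboxylate (isomer mixture)
Conditions: NBS, NaHCO3, NaOAc, THF/H2O (4:1), 0 °C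
Reagents that add atoms: water, O
Why: Achmatowicz rearrangement: bromonium-initiated oxidative opening of the furan to the ene-dione and closure of the carbinol oxygen onto the aldehyde give the 6-hydroxypyranone with the ester on C4 and the methyls on C2 and C5; the isomer mixture is of no consequence.

Step 13
Reactants: 19 methyl 6-hydroxy-2,5-dimethyl-3-oxo-3,6-dihydro-2H-pyran-4-carboxylate
Product: 20 methyl 6-acetoxy-2,5-dimethyl-3-oxo-3,6-dihydro-2H-pyran-4-carboxylate (isomer mixture)
Conditions: Ac2O, pyridine, CH2Cl2, 0 °C
Reagents that add atoms: acetic anhydride, CC(=O)OC(C)=O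
Why: O-Acylation of the lactol under weakly basic conditions at low temperature, which avoids premature ylide formation; both isomers serve equally in step 14.

Step 14
Reactants: 20 methyl 6-acetoxy-2,5-dimethyl-3-oxo-3,6-dihydro-2H-pyran-4-carboxylate; 12 (5S,6R,7S,10S)-6,10-dimethyl-7-[2-(triethylsilyloxy)propan-2-yl]-6-[3-(triethylsilyloxy)propyl]-1-oxaspiro[4.5]dec-2-ene
Product: 22 oxa-bridged cycloadduct (8-oxabicyclo[3.2.1]oct-3-en-2-one with CH3 on C1 and C4 and CO2Me on C3; fused at C6–C7 to the spiro tetrahydrofuran with its oxygen on C7; mixture at the four new sp3 carbons), via oxidopyrylium ylide 21 (not isolated)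
Conditions: 20 (2.5 equiv), Et3N (slow addition), CH2Cl2, rt
Reagents that add atoms: none
Why: Et3N removes the C2 proton of 20 and acetate leaves from C6, so both isomers converge on the 3-oxidopyrylium 21, a cyclic carbonyl ylide. The ylide adds through C2 and C6, suprafacially, across the enol ether C=C of 12 in a concerted but asynchronous [5+2] cycloaddition, the established behaviour of 3-oxidopyrylium ylides from acetoxypyranones toward vinyl ethers. The seven-membered carbocycle is closed by the cycloaddition itself (both σ bonds in one event, no separate exo or endo cyclisation), and the ylide oxygen becomes the one-atom bridge. The step needs one selectivity, the regiochemical pairing: the O-bearing alkene carbon must bond to C2 (methyl-bearing, next to the oxido carbon) and the CH2-bearing alkene carbon to the unsubstituted C6. Three features of the ylide should work in this direction: the C4 ester is conjugated with the oxido group and weakens the bias that this group exerts in the parent ylide, the methyl groups on C2 and C5 shift acceptor-orbital density toward C6, and bonding the nucleophilic β-carbon of the enol ether to C6 avoids making the quaternary bridgehead in the leading bond. This is a bias and not a guarantee, and it is treated as the main risk below. The four new sp3 centres form as a mixture (endo and exo, both faces) and need no control because all become sp2 in step 16; the stereocentres of 12 are untouched. Excess 20 and slow addition of base keep the ylide concentration low so that capture by 12 competes with dimerisation.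

Step 15
Reactants: 22 oxa-bridged cycloadduct
Product: 23 ring-opened hydroxy keto ester (cyclohept-3-en-1-one with CO2Me on C2, CH3 on C3, OH and CH3 on C7; dihydrofuran fused at C5–C6 with its oxygen on C6; tautomer and diastereomer mixture)
Conditions: SmI2 (2.5 equiv), THF, −78 °C; then MeOH
Reagents that add atoms: none
Why: Electron transfer to the alkylidene β-keto ester gives a β-radical enolate, and after the second electron the carbanionoid β-carbon expels the aligned allylic bridge oxygen (reductive β-elimination, the usual course of samarium diiodide with γ-oxygenated unsaturated carbonyls); protonation of the samarium dienolate gives the monocyclic β-keto ester with a tertiary hydroxyl on the former bridgehead, and all tautomers and diastereomers converge in step 16.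

Step 16
Reactants: 23 ring-opened hydroxy keto ester
Product: 25 bis(triethylsilyl) ether of the tropone (ring A complete), via hydroxy dienone 24 (not isolated)
Conditions: DDQ, 1,4-dioxane, 60 °C; then PPTS (cat.), rt
Reagents that add atoms: none
Why: DDQ abstracts hydride from the δ-position of the dienol of the β-keto ester to give the hydroxy dienone (quinone dehydrogenation), and mild acid then lets the tertiary hydroxyl leave through the hydroxytropylium ion (dehydrative aromatisation); at no stage is the spiro ether oxygen β to an enolisable C–H, so it cannot be expelled in place of water.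

Step 17
Reactants: 25 bis(triethylsilyl) ether of the tropone
Product: 26 tropone diol (primary alcohol on the chain; tertiary alcohol on the C5 substituent)
Conditions: HF·pyridine, pyridine/THF, 0 °C to rt
Reagents that add atoms: none
Why: Fluoride-mediated cleavage of both silyl ethers under buffered conditions that neither ionise the tertiary alcohol nor add to the tropone.

Step 18
Reactants: 26 tropone diol
Product: 28 target acid CNP0448476.1, via aldehyde 27 (not isolated)
Conditions: TEMPO (cat.), PhI(OAc)2, MeCN/H2O (1:1), rt
Reagents that add atoms: water, O
Why: Oxoammonium-mediated oxidation takes the primary alcohol through the aldehyde hydrate to the acid; the tertiary alcohol, the tropone and its methyl ester are inert, so the two carboxyl groups end up differentiated without any hydrolysis.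

## Compound list

1 | (S)-(+)-carvone | CC1=CC[C@H](C(C)=C)CC1=O | starting material
2 | (5S)-2,6-dimethyl-5-(prop-1-en-2-yl)cyclohex-2-en-1-one, both C6 epimers | CC1=CC[C@H](C(C)=C)C(C)C1=O | intermediate
3 | (5R,6R)-2,6-dimethyl-6-(prop-2-en-1-yl)-5-(prop-1-en-2-yl)cyclohex-2-en-1-one | O=C1C(C)=CC[C@H](C(C)=C)[C@@]1(C)CC=C | intermediate
4 | (5R,6R)-2,6-dimethyl-6-(prop-2-en-1-yl)-5-(prop-1-en-2-yl)cyclohexan-1-one, both C2 epimers | O=C1C(C)CC[C@H](C(C)=C)[C@@]1(C)CC=C | intermediate
5 | alkyl(disiamyl)borane from 4 (not isolated) | O=C1C(C)CC[C@H](C(C)=C)[C@@]1(C)CCCB(C(C)C(C)C)C(C)C(C)C | intermediate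
6 | (5R,6R)-6-(3-hydroxypropyl)-2,6-dimethyl-5-(prop-1-en-2-yl)cyclohexan-1-one, both C2 epimers | O=C1C(C)CC[C@H](C(C)=C)[C@@]1(C)CCCO | intermediate
7 | (5S,6R)-6-(3-hydroxypropyl)-5-(2-hydroxypropan-2-yl)-2,6-dimethylcyclohexan-1-one, both C2 epimers | O=C1C(C)CC[C@H](C(C)(C)O)[C@@]1(C)CCCO | intermediate
8 | bis(triethylsilyl) ether of 7, both C2 epimers (not isolated) | O=C1C(C)CC[C@H](C(C)(C)O[Si](CC)(CC)CC)[C@@]1(C)CCCO[Si](CC)(CC)CC | intermediate
9 | (2S,5S,6R)-2,6-dimethyl-5-[2-(triethylsilyloxy)propan-2-yl]-6-[3-(triethylsilyloxy)propyl]cyclohexan-1-one | O=C1[C@@H](C)CC[C@H](C(C)(C)O[Si](CC)(CC)CC)[C@@]1(C)CCCO[Si](CC)(CC)CC | intermediate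
10 | (3S,4R,5S,8S)-4,8-dimethyl-5-[2-(triethylsilyloxy)propan-2-yl]-4-[3-(triethylsilyloxy)propyl]-1-oxaspiro[2.5]octane (oxygen axial) | O1C[C@@]12[C@@H](C)CC[C@H](C(C)(C)O[Si](CC)(CC)CC)[C@@]2(C)CCCO[Si](CC)(CC)CC | intermediate
11 | (1S,2R,3S,6S)-2,6-dimethyl-1-(prop-2-yn-1-yl)-3-[2-(triethylsilyloxy)propan-2-yl]-2-[3-(triethylsilyloxy)propyl]cyclohexan-1-ol | C#CC[C@]1(O)[C@@H](C)CC[C@H](C(C)(C)O[Si](CC)(CC)CC)[C@@]1(C)CCCO[Si](CC)(CC)CC | intermediate
12 | (5S,6R,7S,10S)-6,10-dimethyl-7-[2-(triethylsilyloxy)propan-2-yl]-6-[3-(triethylsilyloxy)propyl]-1-oxaspiro[4.5]dec-2-ene (spiro enol ether) | O1C=CC[C@@]12[C@@H](C)CC[C@H](C(C)(C)O[Si](CC)(CC)CC)[C@@]2(C)CCCO[Si](CC)(CC)CC | intermediate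
13 | methyl 3-oxopentanoate | CCC(=O)CC(=O)OC | starting material
14 | chloroacetone | CC(=O)CCl | starting material
15 | methyl 2-ethyl-4-hydroxy-4-methyl-4,5-dihydrofuran-3-carboxylate (not isolated) | CCC1=C(C(=O)OC)C(C)(O)CO1 | intermediate
16 | methyl 2-ethyl-4-methylfuran-3-carboxylate | CCc1occ(C)c1C(=O)OC | intermediate
17 | methyl 2-(1-bromoethyl)-4-methylfuran-3-carboxylate, racemic (not isolated) | CC(Br)c1occ(C)c1C(=O)OC | intermediate
18 | methyl 2-(1-hydroxyethyl)-4-methylfuran-3-carboxylate, racemic | CC(O)c1occ(C)c1C(=O)OC | intermediate
19 | methyl 6-hydroxy-2,5-dimethyl-3-oxo-3,6-dihydro-2H-pyran-4-carboxylate, isomer mixture | CC1OC(O)C(C)=C(C(=O)OC)C1=O | intermediate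
20 | methyl 6-acetoxy-2,5-dimethyl-3-oxo-3,6-dihydro-2H-pyran-4-carboxylate, isomer mixture | CC1OC(OC(C)=O)C(C)=C(C(=O)OC)C1=O | intermediate
21 | 4-(methoxycarbonyl)-2,5-dimethyl-3-oxidopyrylium (not isolated) | Cc1[o+]cc(C)c(C(=O)OC)c1[O-] | intermediate
22 | oxa-bridged [5+2] cycloadduct, bis(triethylsilyl) ether, mixture at the four new sp3 carbons | COC(=O)C1=C(C)C2OC(C)(C1=O)C1O[C@@]3(CC12)[C@@H](C)CC[C@H](C(C)(C)O[Si](CC)(CC)CC)[C@@]3(C)CCCO[Si](CC)(CC)CC | intermediate
23 | ring-opened hydroxy keto ester (cyclohept-3-en-1-one, tertiary OH on C7), tautomer and diastereomer mixture | COC(=O)C1C(C)=CC2C(C(C)(O)C1=O)O[C@@]3(C2)[C@@H](C)CC[C@H](C(C)(C)O[Si](CC)(CC)CC)[C@@]3(C)CCCO[Si](CC)(CC)CC | intermediate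
24 | hydroxy dienone (cyclohepta-2,4-dien-1-one, tertiary OH on C7), diastereomer mixture (not isolated) | COC(=O)C1=C(C)C=C2C(C(C)(O)C1=O)O[C@@]3(C2)[C@@H](C)CC[C@H](C(C)(C)O[Si](CC)(CC)CC)[C@@]3(C)CCCO[Si](CC)(CC)CC | intermediate
25 | tropone, bis(triethylsilyl) ether | COC(=O)c1c(C)cc2c(c(C)c1=O)O[C@@]1(C2)[C@@H](C)CC[C@H](C(C)(C)O[Si](CC)(CC)CC)[C@@]1(C)CCCO[Si](CC)(CC)CC | intermediate
26 | tropone diol | COC(=O)c1c(C)cc2c(c(C)c1=O)O[C@@]1(C2)[C@@H](C)CC[C@H](C(C)(C)O)[C@@]1(C)CCCO | intermediate
27 | tropone aldehyde (not isolated) | COC(=O)c1c(C)cc2c(c(C)c1=O)O[C@@]1(C2)[C@@H](C)CC[C@H](C(C)(C)O)[C@@]1(C)CCC=O | intermediate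
28 | CNP0448476.1 (tropone, spiro dihydrofuran, tertiary alcohol, propanoic acid side chain) | COC(=O)c1c(C)cc2c(c(C)c1=O)O[C@@]1(C2)[C@@H](C)CC[C@H](C(C)(C)O)[C@@]1(C)CCC(=O)O | target

## Step count and least certain steps

Total: 18 steps. Longest linear sequence: 14 steps (steps 1–9, 14–18). The pyranone branch (steps 10–13) has 4 steps.

**Step 14 (key step).** Most likely failure: reversal of the regiochemical pairing, with the nucleophilic enol ether carbon bonding to the methyl-bearing, oxido-flanked ylide carbon. The unsubstituted ylide tends to pair this way with simple vinyl ethers, and the substituents of 21 only bias against it. A second failure is consumption of the ylide by dimerisation.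

Fallback, from 20 and 12, returning at 22: the annulation is run as two ionic steps. A Lewis acid (BF3·OEt2, 2,6-di-tert-butylpyridine, CH2Cl2, −78 °C) ionises 20 to the pyranyl oxocarbenium ion, which can be attacked by the β-carbon of 12 only at its acetal carbon, the future tropone CH. Loss of a proton gives the 6-(4,5-dihydrofuran-3-yl)pyranone F1. Camphorsulfonic acid (CH2Cl2, 0 °C) then protonates the enol ether of F1, and the ketone enol closes through its methyl-bearing α-carbon onto the new oxocarbenium ion (five-membered exo closure across the ring oxygen), giving 22. The regiochemistry is fixed by the polarity of each step. Silyl ethers lost to acid would be put back with TESOTf.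

**Step 15.** Most likely failure: cleavage on the wrong side (the ketone-side C–O bond instead of the allylic one), or plain saturation of the alkene without ring opening, because both bridge bonds are aligned with the reduced π system.

Fallback, from 22, returning at 25: if the ketone-side bond breaks, the product is the 4-hydroxy enone F2. This is not taken through step 16, where its spiro ether oxygen would sit β to an enolisable ketone. It is silylated kinetically (LiN(i-Pr)2, TMSCl, THF, −78 °C) to the bis-silylated cross-conjugated silyl enol ether F3. Saegusa–Ito dehydrogenation (Pd(OAc)2, MeCN) gives the vinylogous ester F4. PPTS in MeOH then removes the silyl group and lets the now vinylogous secondary alcohol leave as water, giving 25.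

**Step 16.** Most likely failure: stalling at the hydroxy dienone, acid-induced acyloin-type shift of the tertiary α-hydroxy ketone, or premature loss of silyl groups.

Fallback, from 23, returning at 25: TMSOTf and Et3N (CH2Cl2, 0 °C) convert 23 into the bis-silylated 2-silyloxy diene F5. Pd(OAc)2 in MeCN dehydrogenates it at the γ,δ-position (Saegusa–Ito type), and PPTS in MeOH removes the tertiary silyl ether and triggers loss of water to 25. A palladium-mediated dehydrogenation of a defined silyl dienol ether thus replaces the quinone hydride abstraction.

**Step 7.** Most likely failure: sluggish addition of the stabilised ylide to a ketone flanked by a quaternary and a tertiary carbon, competing enolisation, or delivery of the methylene to the axial position.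

Fallback, from 9, returning at 10: Wittig methylenation (Ph3P=CH2 from Ph3PCH3Br and KOt-Bu, toluene, 90 °C) gives the exocyclic alkene F6. Epoxidation with mCPBA (NaHCO3, CH2Cl2, 0 °C) should occur anti to the axial methyl on the neighbouring quaternary carbon, which places the oxygen axial as in 10.

**Step 11.** Most likely failure: electrophilic bromination at the free ring α-position, double bromination of the ethyl group, or lactonisation of the hydroxy ester onto the neighbouring carboxylate.

Fallback, from 13, returning at 18: the oxygen is introduced before the furan is made. Bromination of 13 (Br2, CHCl3, 0 °C to rt, with equilibration to the γ-bromide) gives methyl 4-bromo-3-oxopentanoate F7. Displacement with KOAc (DMF, rt) gives methyl 4-acetoxy-3-oxopentanoate F8. Feist–Benary reaction with 14 (pyridine, then acid) gives methyl 2-(1-acetoxyethyl)-4-methylfuran-3-carboxylate F9, and K2CO3 in MeOH releases 18.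

## Further compounds

F1 | step 14 | methyl 2,5-dimethyl-3-oxo-6-(spiro-4,5-dihydrofuran-3-yl)-3,6-dihydro-2H-pyran-4-carboxylate, bis(triethylsilyl) ether, isomer mixture | COC(=O)C1=C(C)C(OC(C)C1=O)C1=CO[C@@]2(C1)[C@@H](C)CC[C@H](C(C)(C)O[Si](CC)(CC)CC)[C@@]2(C)CCCO[Si](CC)(CC)CC
F2 | step 15 | 4-hydroxy enone from ketone-side opening (cyclohept-2-en-1-one, OH on C4), diastereomer mixture | COC(=O)C1=C(C)C(O)C2C(C(C)C1=O)O[C@@]3(C2)[C@@H](C)CC[C@H](C(C)(C)O[Si](CC)(CC)CC)[C@@]3(C)CCCO[Si](CC)(CC)CC
F3 | step 15 | cross-conjugated trimethylsilyl enol ether of F2 with trimethylsilylated secondary alcohol | COC(=O)C1=C(C)C(O[Si](C)(C)C)C2C(C(C)=C1O[Si](C)(C)C)O[C@@]3(C2)[C@@H](C)CC[C@H](C(C)(C)O[Si](CC)(CC)CC)[C@@]3(C)CCCO[Si](CC)(CC)CC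
F4 | step 15 | cross-conjugated dienone (vinylogous ester) with trimethylsilyloxy group on C4 | COC(=O)C1=C(C)C(O[Si](C)(C)C)C2C(=C(C)C1=O)O[C@@]3(C2)[C@@H](C)CC[C@H](C(C)(C)O[Si](CC)(CC)CC)[C@@]3(C)CCCO[Si](CC)(CC)CC
F5 | step 16 | 2-(trimethylsilyloxy) diene of 23 with trimethylsilylated tertiary alcohol | COC(=O)C1=C(O[Si](C)(C)C)C(C)(O[Si](C)(C)C)C2O[C@@]3(CC2C=C1C)[C@@H](C)CC[C@H](C(C)(C)O[Si](CC)(CC)CC)[C@@]3(C)CCCO[Si](CC)(CC)CC
F6 | step 7 | exocyclic methylene compound from 9 | C=C1[C@@H](C)CC[C@H](C(C)(C)O[Si](CC)(CC)CC)[C@@]1(C)CCCO[Si](CC)(CC)CC
F7 | step 11 | methyl 4-bromo-3-oxopentanoate, racemic | CC(Br)C(=O)CC(=O)OC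
F8 | step 11 | methyl 4-acetoxy-3-oxopentanoate, racemic | CC(OC(C)=O)C(=O)CC(=O)OC
F9 | step 11 | methyl 2-(1-acetoxyethyl)-4-methylfuran-3-carboxylate, racemic | CC(OC(C)=O)c1occ(C)c1C(=O)OC
A1 | alternative 1 | 2-ethoxy-5-methyl-6-[(2S)-6-methyl-7-(trimethylsilyl)hept-5-en-2-yl]-3,4-dihydro-2H-pyran (acetal epimers, either alkene geometry) | CCOC1CCC(C)=C(O1)[C@@H](C)CCC=C(C)C[Si](C)(C)C
A2 | alternative 1 | bicyclic methyl ketal with isopropenyl group | CO[C@@]1(O2)[C@@H](C)CC[C@H](C(C)=C)[C@@]1(C)CCC2OCC
A3 | alternative 2 | (E)-tert-butyldimethyl[(2-methylbuta-1,3-dien-1-yl)oxy]silane | C=C/C(C)=C/O[Si](C)(C)C(C)(C)C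
A4 | alternative 2 | ethyl (E)-3-methyl-4-oxobut-2-enoate | CCOC(=O)/C=C(\C)C=O
A5 | alternative 2 | cyclohexene with formyl-bearing quaternary carbon, trans ester and silyloxy group | CC(C)(C)[Si](C)(C)O[C@H]1C(C)=CC[C@H](C(=O)OCC)[C@@]1(C)C=O
A6 | alternative 3 | cis-fused tetrahydrofuran–2,6-dimethylcyclohexanone carrying ring C | CC1CC2C(C(C)C1=O)O[C@@]1(C2)[C@@H](C)CC[C@H](C(C)(C)O[Si](CC)(CC)CC)[C@@]1(C)CCC(=O)OC
A7 | alternative 3 | methyl diazoacetate | COC(=O)C=[N+]=[N-]
A8 | alternative 3 | ring-enlarged cycloheptanone β-keto ester | COC(=O)C1C(C)CC2C(C(C)C1=O)O[C@@]1(C2)[C@@H](C)CC[C@H](C(C)(C)O[Si](CC)(CC)CC)[C@@]1(C)CCC(=O)OC
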